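The readings are calculated for an exercise; the scatter is artificial.

Reagent is what I count first in these flasks, for the plateaus of the earlier runs go with its charge.

| setting | epsilon | gamma | zeta | winter | dawn | midnight | autumn |
|---|---|---|---|---|---|---|---|
| substrate | 20 mM | 20 mM | 20 mM | 20 mM | 20 mM (fed, over 1.5 h) | 20 mM | 20 mM |
| reagent | 14 mM | 9.4 mM | 21 mM | 14.0 mM (fed, over 1.5 h) | 14.0 mM | 14.0 mM (in portions, 3, over 1.5 h) | 14.0 mM |
| remark | run made earlier | run made earlier | run made earlier | all else is in the flask from the start; the feed brings no volume worth counting | all else is in the flask from the start; the feed brings no volume worth counting | first portion at the start, last at 1.5 h | everything together at the start |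
| time |  |  |  | 4.0 h | 4.0 h | 4.0 h | 4.0 h |

- epsilon (time / h: target / %): 0.417: 33; 0.833: 51; 1.33: 58; 1.50: 61; 2.00: 70; 2.50: 65
- gamma (time / h: target / %): 0.200: 8; 0.667: 35; 1.00: 40; 2.00: 48; 2.50: 47; 3.00: 48
- zeta (time / h: target / %): 0.200: 21; 0.667: 57; 1.00: 72; 2.00: 75; 2.50: 78; 3.00: 75

(standard deviation of a reading: 2 percentage points)

- what was read earlier has a scatter of 2 percentage points, one standard deviation

- the flask with the highest amount of target, in percent of the substrate charged ("all alike" if they lie within 1.5 percentage points) (winter / dawn / midnight / autumn / all alike)
- final target, as a percentage of the substrate charged, in winter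
- final target, as a percentage of the substrate charged, in dawn
- final target, as a percentage of the substrate charged, in midnight
- final target, as a percentage of the substrate charged, in autumn

The fastest rung of my ladder is the making of target: the zeta run reads 72% at 1.00 h against a mean of 76.0% in its readings from 2.00 h on, and the gamma run reads 40% at 1.00 h and 48% at 2.00 h. The next rung is the addition in winter, dawn and midnight, whose feeds and last portion end at 1.5 h, later than that first stretch. The slowest rung is the asked 4.0 h, later than the addition and that stretch together, so I expect to read plateaus rather than rates.

I therefore reckon as if the making of target were over by the asked time and ask what it leaves free. If each reagent gives one target, reagent is the limiting reagent by charge and target stops at the reagent ceiling, the reagent charge as a fraction of the substrate charge, in winter, dawn, midnight and autumn alike 70.0%, which leaves 30.0% of the substrate spare. In the gamma run that ceiling is 47.0% and the last reading is 48%. In the zeta run it is 105%, above the whole charge, yet the late readings average 76.0%, so by these readings about a quarter of the substrate goes elsewhere there. My own figure is the ceiling, and I put autumn, with the charges of the epsilon run, close under it.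

The forecast gives 67% for autumn, 68% for dawn, 64% for midnight and 62% for winter, with dawn highest, holding that “substrate seems to leak away by a path that doesn't use reagent”.

The flasks give 67.4% in autumn, the highest, then 65.5% in dawn, 60.8% in winter and 59.0% in midnight, which is 5 percentage points below the forecast.

    substrate + reagent → intermediate + released group (k = 15.5 L mol⁻¹ min⁻¹)
    intermediate → target (k = 0.0337 min⁻¹)
    substrate + released group → side product (k = 3.35 L mol⁻¹ min⁻¹)
    reagent + target → over-reaction product (k = 0.189 L mol⁻¹ min⁻¹)

In autumn at 0.0458 h the half-life of substrate by the making of intermediate, 0.10 h, is shorter than the 0.55 h by the loss to side product, whereas at 4.00 h it is longer, 4.3 h against 0.47 h. Autumn ends with side product at 31.7%, beside the 30.0% the ceiling left spare. A neighbour of autumn charged with 50 mM of substrate has a ceiling of 28.0%; that flask gives 28.0% of target, with reagent at 0% and 44.0% of its substrate still standing.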